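**Remark (assumption):** the target is read as the centrosymmetric α-truxillate (1α,2α,3β,4β) of two ferulic acid units, esterified twice with (4R,4aS,6R,7S,7aR)-2,4,7-trimethyloctahydro-1H-cyclopenta[c]pyridin-6-ol. Compounds 1 and 13 are taken as catalogue items.

## Retrosynthetic overview

- Both ester C–O bonds are cut (Mitsunobu, inversion at C6) to give the di-O-benzyl α-truxillic acid 20 (crystal-state [2+2] of O-benzylferulic acid, cyclobutane made separately) and two molecules of the 6-epi alcohol 17.
- The route rests on one feature: C1 is a CH2 bonded to N2 and to the ring-fusion carbon C7a, and C7a is β to the oxygen-bearing C6 through the methyl-bearing C7. C1–C7a is therefore cut as a 6-exo addition of an N–CH2 radical (from N–CH2SiMe3 by electron transfer and desilylation) to a C7=C7a cyclopentenone; the piperidine closes last, onto the existing five-membered ring.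
- Enone 14 comes from the bridged lactone 6 (2-oxabicyclo[3.2.1]oct-6-en-3-one): exo-methylation fixes C4 against C4a, then reduction, tosylation, allylic alcohol oxidation, α-iodination/Stille methylation and amination.
- Lactone 6 comes from (1S,4R)-cis-4-acetoxycyclopent-2-en-1-ol by Pd-catalysed malonate substitution with retention, which supplies C4a.

Key step: step 11

## Route

**Step 1**
Reactants: 1 (1S,4R)-cis-4-acetoxycyclopent-2-en-1-ol; 2 dimethyl malonate
Product: 3 dimethyl 2-[(1R,4S)-4-hydroxycyclopent-2-en-1-yl]propanedioate (cis)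
Conditions: NaH, THF, 0 °C; Pd(PPh3)4 (3 mol %), rt
Reagents that add atoms: none
Why: Tsuji–Trost allylic alkylation; Pd(0) ionises the acetate anti and the soft malonate attacks the π-allyl anti to Pd at the terminus remote from the hydroxyl, so net retention should give the cis-1,4 product and carry the acetate configuration over to the future C4a.

**Step 2**
Reactants: 3 dimethyl 2-[(1R,4S)-4-hydroxycyclopent-2-en-1-yl]propanedioate
Product: 4 methyl 2-[(1S,4S)-4-hydroxycyclopent-2-en-1-yl]acetate (cis)
Conditions: NaCl, H2O (2 equiv), DMSO, 150 °C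
Reagents that add atoms: none
Why: Krapcho dealkoxycarbonylation (chloride demethylates one ester, the carboxylate loses CO2 and water protonates the enolate) under neutral conditions that leave the allylic alcohol and the ring stereocentres untouched.

**Step 3**
Reactants: 4 methyl 2-[(1S,4S)-4-hydroxycyclopent-2-en-1-yl]acetate
Product: 6 (1S,5S)-2-oxabicyclo[3.2.1]oct-6-en-3-one, via hydroxy acid 5 (not isolated)
Conditions: LiOH, THF/H2O, 0 °C; aq HCl to pH 3–4; then EDC·HCl, DMAP, CH2Cl2 (0.01 M), 0 °C to rt
Reagents that add atoms: none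
Why: Saponification followed by carbodiimide (Steglich-type) lactonisation; the cis-1,3 placement of OH and CH2CO2H allows closure of the bridged δ-lactone, and the neutral conditions avoid acid-promoted allylic transposition to the fused γ-lactone.

**Step 4**
Reactants: 6 (1S,5S)-2-oxabicyclo[3.2.1]oct-6-en-3-one
Product: 7 (1S,4R,5R)-4-methyl-2-oxabicyclo[3.2.1]oct-6-en-3-one
Conditions: LDA (1.05 equiv), THF, −78 °C; MeI, −78 to −40 °C
Reagents that add atoms: iodomethane, CI
Why: Kinetic lactone enolate alkylation; MeI should attack C4 of the rigid bicycle axially on the exo face, anti to the etheno bridge, which sets C4 (R) relative to the bridgehead that becomes C4a.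

**Step 5**
Reactants: 7 (1S,4R,5R)-4-methyl-2-oxabicyclo[3.2.1]oct-6-en-3-one
Product: 8 (1S,4R)-4-[(2R)-1-hydroxypropan-2-yl]cyclopent-2-en-1-ol
Conditions: LiAlH4, THF, 0 °C
Reagents that add atoms: none
Why: Hydride reduction of the lactone to the diol is faster than enolisation, so C4 is carried over intact and is no longer epimerisable afterwards.

**Step 6**
Reactants: 8 (1S,4R)-4-[(2R)-1-hydroxypropan-2-yl]cyclopent-2-en-1-ol
Product: 9 (2R)-2-[(1R,4S)-4-hydroxycyclopent-2-en-1-yl]propyl 4-methylbenzenesulfonate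
Conditions: TsCl (1.05 equiv), Et3N, DMAP (cat.), CH2Cl2, 0 °C
Reagents that add atoms: 4-methylbenzenesulfonyl chloride, Cc1ccc(S(=O)(=O)Cl)cc1
Why: Chemoselective sulfonylation of the primary over the secondary allylic alcohol; the tosylate masks the hydroxyl (no oxa-Michael closure onto the later enone) and is the leaving group for the amination.

**Step 7**
Reactants: 9 (2R)-2-[(1R,4S)-4-hydroxycyclopent-2-en-1-yl]propyl 4-methylbenzenesulfonate
Product: 10 (2R)-2-[(1R)-4-oxocyclopent-2-en-1-yl]propyl 4-methylbenzenesulfonate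
Conditions: MnO2 (excess), CH2Cl2, rt
Reagents that add atoms: none
Why: MnO2 oxidation of the allylic alcohol gives the C6 ketone conjugated with C7=C7a under neutral heterogeneous conditions that should not epimerise the γ-centre C4a.

**Step 8**
Reactants: 10 (2R)-2-[(1R)-4-oxocyclopent-2-en-1-yl]propyl 4-methylbenzenesulfonate
Product: 11 (2R)-2-[(1S)-3-iodo-4-oxocyclopent-2-en-1-yl]propyl 4-methylbenzenesulfonate
Conditions: I2, pyridine/CH2Cl2, 0 °C to rt
Reagents that add atoms: iodine, II
Why: Johnson α-iodination of the enone (pyridine conjugate addition, iodination of the enolate, E1cB loss of pyridine) places iodine on C7 only.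

**Step 9**
Reactants: 11 (2R)-2-[(1S)-3-iodo-4-oxocyclopent-2-en-1-yl]propyl 4-methylbenzenesulfonate
Product: 12 (2R)-2-[(1R)-3-methyl-4-oxocyclopent-2-en-1-yl]propyl 4-methylbenzenesulfonate
Conditions: Me4Sn, PdCl2(PhCN)2 (5 mol %), AsPh3, CuI, NMP, 80 °C
Reagents that add atoms: tetramethylstannane, C[Sn](C)(C)C
Why: Stille coupling of the α-iodoenone installs the C7 methyl under neutral conditions; the primary alkyl tosylate does not add oxidatively to the arsine-ligated Pd(0).

**Step 10**
Reactants: 12 (2R)-2-[(1R)-3-methyl-4-oxocyclopent-2-en-1-yl]propyl 4-methylbenzenesulfonate; 13 N-methyl-1-(trimethylsilyl)methanamine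
Product: 14 (4R)-2-methyl-4-{(2R)-1-[methyl(trimethylsilylmethyl)amino]propan-2-yl}cyclopent-2-en-1-one
Conditions: 13 (3 equiv), iPr2NEt, NaI (cat.), MeCN, 60 °C
Reagents that add atoms: none
Why: SN2 N-alkylation of the secondary α-silylamine by the primary tosylate (iodide catalysis); any aza-Michael addition to the α-methyl enone is reversible and no stereocentre is involved.

**Step 11**
Reactants: 14 (4R)-2-methyl-4-{(2R)-1-[methyl(trimethylsilylmethyl)amino]propan-2-yl}cyclopent-2-en-1-one
Product: 16 (4R,4aS,7S,7aR)-2,4,7-trimethyloctahydro-6H-cyclopenta[c]pyridin-6-one, via 7-epi ketone 15 (not isolated)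
Conditions: [Ir(ppy)2(dtbbpy)]PF6 (1 mol %), MeCN/MeOH 4:1 (0.02 M), blue LEDs (450 nm), Ar, rt; then K2CO3, MeOH, rt
Reagents that add atoms: none
Why: Photoexcited Ir(III) oxidises the tertiary amine, the aminium radical cation gives up Me3Si+ to methanol faster than it loses an α-proton, the N–CH2 radical adds to C7a, and Ir(II) reduces the α-keto radical to the enolate, which methanol protonates at C7, so the sequence is redox-neutral. The closest known reaction type is the photosensitised electron-transfer cyclisation of α-silylamines onto tethered enones (α-aminoalkyl radical conjugate addition). The piperidine ring closes 6-exo-trig by forming C1–C7a. C7a is set by the tether, which hangs from C4a on one face of the cyclopentenone and can reach the neighbouring C7a only from that face, so the fusion is cis; C7 is set thermodynamically, because base equilibration of the α-methyl ketone (kinetic epimer 15 included) should place the methyl on the convex face, trans to C1. The step needs radical formation only at the CH2 that becomes C1, which the C–Si bond secures against N-CH3 and C3–H, and ring closure faster than radical quenching, which the pairing of a nucleophilic radical with an electron-poor enone under dilute degassed conditions should secure.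

**Step 12**
Reactants: 16 (4R,4aS,7S,7aR)-2,4,7-trimethyloctahydro-6H-cyclopenta[c]pyridin-6-one
Product: 17 (4R,4aS,6S,7S,7aR)-2,4,7-trimethyloctahydro-1H-cyclopenta[c]pyridin-6-ol
Conditions: NaBH4, MeOH, −20 to 0 °C
Reagents that add atoms: none
Why: Hydride reduction; the concave face of C6 is screened by C1 and C4 of the folded piperidine ring, so the small hydride should enter from the convex face and leave the hydroxyl on the concave face, trans to the C7 methyl (6S).

**Step 13**
Reactants: 18 ferulic acid
Product: 19 (E)-3-[4-(benzyloxy)-3-methoxyphenyl]prop-2-enoic acid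
Conditions: BnBr (1.1 equiv), NaOH (2.2 equiv), EtOH/H2O, reflux; then aq HCl
Reagents that add atoms: benzyl bromide, BrCc1ccccc1
Why: Williamson etherification; in aqueous ethanol the phenoxide is alkylated in preference to the carboxylate and any benzyl ester is saponified in the same pot.

**Step 14**
Reactants: 19 (E)-3-[4-(benzyloxy)-3-methoxyphenyl]prop-2-enoic acid (two molecules)
Product: 20 (1α,2α,3β,4β)-2,4-bis[4-(benzyloxy)-3-methoxyphenyl]cyclobutane-1,3-dicarboxylic acid
Conditions: hν (medium-pressure Hg lamp, Pyrex, λ > 300 nm), recrystallised powder, rt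
Reagents that add atoms: none
Why: Topochemical [2+2] photodimerisation; in an α-type lattice (hydrogen-bonded acid pairs stacked head-to-tail across an inversion centre, C=C separation below about 4.2 Å) the trans alkenes should join to the centrosymmetric α-truxillic acid, all four ring stereocentres being fixed by the lattice.

**Step 15**
Reactants: 17 (4R,4aS,6S,7S,7aR)-2,4,7-trimethyloctahydro-1H-cyclopenta[c]pyridin-6-ol (2.4 equiv); 20 (1α,2α,3β,4β)-2,4-bis[4-(benzyloxy)-3-methoxyphenyl]cyclobutane-1,3-dicarboxylic acid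
Product: 21 bis[(4R,4aS,6R,7S,7aR)-2,4,7-trimethyloctahydro-1H-cyclopenta[c]pyridin-6-yl] (1α,2α,3β,4β)-2,4-bis[4-(benzyloxy)-3-methoxyphenyl]cyclobutane-1,3-dicarboxylate
Conditions: PPh3, DIAD, THF, 0 °C to rt
Reagents that add atoms: none
Why: Double Mitsunobu esterification; each carboxylate displaces the alkoxyphosphonium at C6 by SN2, turning 6S into the required 6R ester, while the neutral conditions leave the cyclobutane centres and the tertiary amines untouched.

**Step 16**
Reactants: 21 the di-O-benzyl diester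
Product: 22 bis[(4R,4aS,6R,7S,7aR)-2,4,7-trimethyloctahydro-1H-cyclopenta[c]pyridin-6-yl] (1α,2α,3β,4β)-2,4-bis(4-hydroxy-3-methoxyphenyl)cyclobutane-1,3-dicarboxylate (CNP0283097.2)
Conditions: H2 (1 atm), Pd/C, EtOAc/MeOH, AcOH (cat.), rt
Reagents that add atoms: none
Why: Hydrogenolysis of the two benzyl aryl ethers; the secondary alkyl esters, the tertiary amines and the cyclobutane C–C bonds are not cleaved under these conditions.

## Compound list

1 | (1S,4R)-cis-4-acetoxycyclopent-2-en-1-ol | O[C@H]1C[C@@H](OC(C)=O)C=C1 | starting material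
2 | dimethyl malonate | COC(=O)CC(=O)OC | starting material
3 | dimethyl 2-[(1R,4S)-4-hydroxycyclopent-2-en-1-yl]propanedioate | O[C@H]1C[C@@H](C(C(=O)OC)C(=O)OC)C=C1 | intermediate
4 | methyl 2-[(1S,4S)-4-hydroxycyclopent-2-en-1-yl]acetate | O[C@H]1C[C@@H](CC(=O)OC)C=C1 | intermediate
5 | 2-[(1S,4S)-4-hydroxycyclopent-2-en-1-yl]acetic acid | O[C@H]1C[C@@H](CC(=O)O)C=C1 | intermediate (not isolated)
6 | (1S,5S)-2-oxabicyclo[3.2.1]oct-6-en-3-one | O1[C@H]2C[C@@H](CC1=O)C=C2 | intermediate
7 | (1S,4R,5R)-4-methyl-2-oxabicyclo[3.2.1]oct-6-en-3-one | O1[C@H]2C[C@@H]([C@@H](C)C1=O)C=C2 | intermediate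
8 | (1S,4R)-4-[(2R)-1-hydroxypropan-2-yl]cyclopent-2-en-1-ol | O[C@H]1C[C@@H]([C@@H](C)CO)C=C1 | intermediate
9 | (2R)-2-[(1R,4S)-4-hydroxycyclopent-2-en-1-yl]propyl 4-methylbenzenesulfonate | O[C@H]1C[C@@H]([C@@H](C)COS(=O)(=O)c2ccc(C)cc2)C=C1 | intermediate
10 | (2R)-2-[(1R)-4-oxocyclopent-2-en-1-yl]propyl 4-methylbenzenesulfonate | O=C1C[C@@H]([C@@H](C)COS(=O)(=O)c2ccc(C)cc2)C=C1 | intermediate
11 | (2R)-2-[(1S)-3-iodo-4-oxocyclopent-2-en-1-yl]propyl 4-methylbenzenesulfonate | O=C1C[C@@H]([C@@H](C)COS(=O)(=O)c2ccc(C)cc2)C=C1I | intermediate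
12 | (2R)-2-[(1R)-3-methyl-4-oxocyclopent-2-en-1-yl]propyl 4-methylbenzenesulfonate | O=C1C[C@@H]([C@@H](C)COS(=O)(=O)c2ccc(C)cc2)C=C1C | intermediate
13 | N-methyl-1-(trimethylsilyl)methanamine | CNC[Si](C)(C)C | starting material
14 | (4R)-2-methyl-4-{(2R)-1-[methyl(trimethylsilylmethyl)amino]propan-2-yl}cyclopent-2-en-1-one | O=C1C[C@@H]([C@@H](C)CN(C)C[Si](C)(C)C)C=C1C | intermediate
15 | (4R,4aS,7R,7aR)-2,4,7-trimethyloctahydro-6H-cyclopenta[c]pyridin-6-one (7-epimer) | O=C1C[C@@H]2[C@@H](CN(C)C[C@@H]2C)[C@H]1C | intermediate (not isolated)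
16 | (4R,4aS,7S,7aR)-2,4,7-trimethyloctahydro-6H-cyclopenta[c]pyridin-6-one | O=C1C[C@@H]2[C@@H](CN(C)C[C@@H]2C)[C@@H]1C | intermediate
17 | (4R,4aS,6S,7S,7aR)-2,4,7-trimethyloctahydro-1H-cyclopenta[c]pyridin-6-ol | O[C@H]1C[C@@H]2[C@@H](CN(C)C[C@@H]2C)[C@@H]1C | intermediate
18 | ferulic acid | COc1cc(/C=C/C(=O)O)ccc1O | starting material
19 | (E)-3-[4-(benzyloxy)-3-methoxyphenyl]prop-2-enoic acid | COc1cc(/C=C/C(=O)O)ccc1OCc1ccccc1 | intermediate
20 | (1α,2α,3β,4β)-2,4-bis[4-(benzyloxy)-3-methoxyphenyl]cyclobutane-1,3-dicarboxylic acid | COc1cc([C@H]2[C@H](C(=O)O)[C@H](c3ccc(OCc4ccccc4)c(OC)c3)[C@H]2C(=O)O)ccc1OCc1ccccc1 | intermediate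
21 | di-O-benzyl diester of 20 with two units of the 6R alcohol | COc1cc([C@H]2[C@H](C(=O)O[C@@H]3C[C@@H]4[C@@H](CN(C)C[C@@H]4C)[C@@H]3C)[C@H](c3ccc(OCc5ccccc5)c(OC)c3)[C@H]2C(=O)O[C@@H]2C[C@@H]3[C@@H](CN(C)C[C@@H]3C)[C@@H]2C)ccc1OCc1ccccc1 | intermediate
22 | CNP0283097.2 | COc1cc([C@H]2[C@H](C(=O)O[C@@H]3C[C@@H]4[C@@H](CN(C)C[C@@H]4C)[C@@H]3C)[C@H](c3ccc(O)c(OC)c3)[C@H]2C(=O)O[C@@H]2C[C@@H]3[C@@H](CN(C)C[C@@H]3C)[C@@H]2C)ccc1O | target

## Step count and risks

Total: 16 steps. Longest linear sequence: 14 steps (steps 1–12, 15, 16); steps 13–14 form the convergent branch.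

**Step 11 (photoredox ring closure).** Back electron transfer or α-deprotonation of the aminium radical cation may outrun desilylation, or the open-chain aminoalkyl radical may be reduced before it closes, so that desilylated acyclic amine accumulates. The fallback sets out from 12 and generates the same N–CH2 radical by irreversible loss of CO2 from a carboxylate instead of by C–Si fragmentation. Tosylate 12 would be alkylated with sarcosine tert-butyl ester (iPr2NEt, NaI, MeCN) to the tert-butyl N-methyl-N-alkylglycinate F1. Trifluoroacetic acid would free the amino acid F2. Photoredox decarboxylative conjugate addition ([Ir{dF(CF3)ppy}2(dtbbpy)]PF6, K2HPO4, DMF, blue LEDs) followed by the same K2CO3/MeOH equilibration would return to the route at 16.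

**Step 14 (crystal-state photodimerisation).** The lattice of 19 may not stack neighbouring alkenes antiparallel within reaction distance, so the crystal is photostable or dimerises head-to-head. The fallback sets out from 18 and changes the crystal and the end game. Ferulic acid would be acetylated (Ac2O, pyridine) to the 4-O-acetyl acid F3, whose crystals would be irradiated to the diacetoxy α-truxillic acid F4. Mitsunobu coupling of F4 with 17 as in step 15 would give the di-O-acetyl diester F5. Mild methanolysis of the two aryl acetates (K2CO3, MeOH, 0 °C) in place of hydrogenolysis would return to the route at 22.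

**Step 15 (double Mitsunobu).** The second esterification may stall, and the alkoxyphosphonium at the hindered C6 may eliminate instead of being displaced by the bulky cyclobutanecarboxylate. The fallback sets out from 17 and separates inversion from coupling. Mitsunobu reaction with the small, more acidic 4-nitrobenzoic acid would give the inverted 4-nitrobenzoate F6, and methanolysis (K2CO3, MeOH) would give the 6R alcohol F7. Diacid 20 would be converted with oxalyl chloride and catalytic DMF into the bis(acid chloride) F8. Acylation of F7 with F8 with retention (pyridine, DMAP, CH2Cl2, 0 °C; no stronger amine base, to avoid ketene formation) would return to the route at 21.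

## Further compounds

F1 | step 11 | tert-butyl N-methyl-N-{(2R)-2-[(1R)-3-methyl-4-oxocyclopent-2-en-1-yl]propyl}glycinate | O=C1C[C@@H]([C@@H](C)CN(C)CC(=O)OC(C)(C)C)C=C1C
F2 | step 11 | N-methyl-N-{(2R)-2-[(1R)-3-methyl-4-oxocyclopent-2-en-1-yl]propyl}glycine | O=C1C[C@@H]([C@@H](C)CN(C)CC(=O)O)C=C1C
F3 | step 14 | (E)-3-(4-acetoxy-3-methoxyphenyl)prop-2-enoic acid | COc1cc(/C=C/C(=O)O)ccc1OC(C)=O
F4 | step 14 | (1α,2α,3β,4β)-2,4-bis(4-acetoxy-3-methoxyphenyl)cyclobutane-1,3-dicarboxylic acid | COc1cc([C@H]2[C@H](C(=O)O)[C@H](c3ccc(OC(C)=O)c(OC)c3)[C@H]2C(=O)O)ccc1OC(C)=O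
F5 | step 14 | di-O-acetyl diester of F4 with two units of the 6R alcohol | COc1cc([C@H]2[C@H](C(=O)O[C@@H]3C[C@@H]4[C@@H](CN(C)C[C@@H]4C)[C@@H]3C)[C@H](c3ccc(OC(C)=O)c(OC)c3)[C@H]2C(=O)O[C@@H]2C[C@@H]3[C@@H](CN(C)C[C@@H]3C)[C@@H]2C)ccc1OC(C)=O
F6 | step 15 | (4R,4aS,6R,7S,7aR)-2,4,7-trimethyloctahydro-1H-cyclopenta[c]pyridin-6-yl 4-nitrobenzoate | O=C(O[C@@H]1C[C@@H]2[C@@H](CN(C)C[C@@H]2C)[C@@H]1C)c1ccc([N+](=O)[O-])cc1
F7 | step 15 | (4R,4aS,6R,7S,7aR)-2,4,7-trimethyloctahydro-1H-cyclopenta[c]pyridin-6-ol | O[C@@H]1C[C@@H]2[C@@H](CN(C)C[C@@H]2C)[C@@H]1C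
F8 | step 15 | (1α,2α,3β,4β)-2,4-bis[4-(benzyloxy)-3-methoxyphenyl]cyclobutane-1,3-dicarbonyl dichloride | COc1cc([C@H]2[C@H](C(=O)Cl)[C@H](c3ccc(OCc4ccccc4)c(OC)c3)[C@H]2C(=O)Cl)ccc1OCc1ccccc1
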